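**Retrosynthetic overview**
1. Last bond: N–C of the 13-carbon chain, by reductive amination of the N–H cis-fused isoxazolidine with 13-(pyridin-3-yl)tridecanal (from 3-picoline and a C12 bromide).
2. Isoxazolidine ring (formed second): O–C3 closure as the cyclic hemiketal of a cis-2-(N-hydroxyamino)cyclopentyl ketone, then silane reduction of the oxocarbenium ion from the convex face (sets C3).
3. Ketone side chain: acetylide of 3-(octa-1,7-diynyl)pyridine added to a cyclopentene carbaldehyde, oxidation, full hydrogenation (sets C3a cis to N).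
4. Cyclopentene ring (formed first): amine-catalysed aza-Michael addition of BocNH–OTBS to (E)-hex-2-enedial, then intramolecular aldol condensation of the resulting enamine (sets C6a).
5. Three fragments (ring core, C8 pyridyl diyne, C13 pyridyl aldehyde) are made separately and joined late.

Assumption: the carbamate nitrogen attacks the imidazolidinone-bound iminium ion on the face opposite the benzyl group, as carbon nucleophiles do; dialdehydes 2 and 4 are used as freshly made solutions.

**Route**

Step 1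
Reactants: 1 2,5-dimethoxytetrahydrofuran
Product: 2 succinaldehyde
Conditions: H2O, 90 °C, 2 h; MeOH distilled off; CH2Cl2 extraction; used at once
Reagents that add atoms: water (O)
Why: Hydrolysis of the cyclic bis-acetal releases the 1,4-dialdehyde (acetal hydrolysis).

Step 2
Reactants: 2 succinaldehyde (3 equiv); 3 (triphenylphosphoranylidene)acetaldehyde
Product: 4 (E)-hex-2-enedial
Conditions: CH2Cl2, 0 °C to rt, 16 h
Reagents that add atoms: none
Why: Wittig olefination with a stabilised ylide is E-selective, and excess dialdehyde keeps it to mono-olefination.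

Step 3
Reactants: 5 tert-butyl N-hydroxycarbamate
Product: 6 tert-butyl N-[(tert-butyldimethylsilyl)oxy]carbamate
Conditions: t-BuMe2SiCl, Et3N, CH2Cl2, 0 °C to rt
Reagents that add atoms: tert-butyldimethylsilyl chloride, CC(C)(C)[Si](C)(C)Cl
Why: O-silylation of the acidic N–OH leaves an N–H carbamate that can only react through nitrogen (silyl protection).

Step 4
Reactants: 4 (E)-hex-2-enedial; 6 tert-butyl N-[(tert-butyldimethylsilyl)oxy]carbamate (1.2 equiv)
Product: 8 tert-butyl N-[(tert-butyldimethylsilyl)oxy]-N-[(1R)-2-formylcyclopent-2-en-1-yl]carbamate, via aldol adduct 7 (not isolated)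
Conditions: cis-5-benzyl-2-tert-butyl-3-methylimidazolidin-4-one·TsOH (20 mol%; the enantiomer that delivers the (1R) product), CHCl3, −20 °C, 24 h, then rt
Reagents that add atoms: none
Why: Iminium activation lets the carbamate nitrogen add to the β-carbon from the face opposite the catalyst benzyl group (the chosen enantiomer sets R at the N-bearing carbon), and the resulting enamine closes the five-membered ring onto the tethered aldehyde and dehydrates (aza-Michael/intramolecular aldol condensation cascade).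

Step 5
Reactants: 9 3-bromopyridine; 10 octa-1,7-diyne (4 equiv)
Product: 11 3-(octa-1,7-diyn-1-yl)pyridine
Conditions: PdCl2(PPh3)2 (2 mol%), CuI (4 mol%), Et3N, 50 °C
Reagents that add atoms: none
Why: Sonogashira coupling; excess diyne suppresses double arylation.

Step 6
Reactants: 11 3-(octa-1,7-diyn-1-yl)pyridine; 8 tert-butyl N-[(tert-butyldimethylsilyl)oxy]-N-[(1R)-2-formylcyclopent-2-en-1-yl]carbamate
Product: 13 tert-butyl N-[(tert-butyldimethylsilyl)oxy]-N-[(1R)-2-[1-hydroxy-9-(pyridin-3-yl)nona-2,8-diyn-1-yl]cyclopent-2-en-1-yl]carbamate (carbinol epimers), via lithium acetylide 12 (not isolated)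
Conditions: n-BuLi (1.05 equiv), THF, −78 °C, 30 min; then 8, −78 to −40 °C; H2O quench
Reagents that add atoms: none
Why: 1,2-Addition of a lithium acetylide to the enal; the new carbinol centre is formed unselectively and is removed by oxidation in the next step.

Step 7
Reactants: 13 propargylic/allylic alcohol from step 6
Product: 14 tert-butyl N-[(tert-butyldimethylsilyl)oxy]-N-[(1R)-2-[9-(pyridin-3-yl)nona-2,8-diynoyl]cyclopent-2-en-1-yl]carbamate
Conditions: Dess–Martin periodinane (1.3 equiv), CH2Cl2, 0 °C to rt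
Reagents that add atoms: none
Why: Dess–Martin oxidation of the doubly activated secondary alcohol is neutral and tolerates pyridine, silyl ether and carbamate.

Step 8
Reactants: 14 ynone from step 7
Product: 15 tert-butyl N-[(tert-butyldimethylsilyl)oxy]-N-[(1R,2S)-2-[9-(pyridin-3-yl)nonanoyl]cyclopentyl]carbamate
Conditions: H2 (1 atm), Pd on carbon (10 wt% Pd), EtOAc, rt
Reagents that add atoms: none
Why: Heterogeneous hydrogenation saturates both alkynes and the ring C=C; syn delivery of H2 to the face anti to the bulky N(Boc)OTBS group places the acyl group cis to nitrogen (2S).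

Step 9
Reactants: 15 cis ketone from step 8
Product: 17 tert-butyl (3aS,6aR)-3-hydroxy-3-[8-(pyridin-3-yl)octyl]hexahydro-1H-cyclopenta[c]isoxazole-1-carboxylate (C3 anomers), via N-hydroxy carbamate 16 (not isolated)
Conditions: HF·pyridine, THF, 0 °C to rt
Reagents that add atoms: none
Why: Desilylation frees the N–OH group, which adds to the cis ketone to give the bicyclic hemiketal (ring–chain tautomerism); only the cis isomer can close.

Step 10
Reactants: 17 hemiketal from step 9
Product: 19 (3S,3aS,6aR)-3-[8-(pyridin-3-yl)octyl]hexahydro-1H-cyclopenta[c]isoxazole, via N-Boc isoxazolidine 18 (not isolated)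
Conditions: Et3SiH (5 equiv), CF3CO2H/CH2Cl2 (1:4), −20 °C to rt; aq. NaHCO3 work-up
Reagents that add atoms: none
Why: Acid ionises the hemiketal to a cyclic oxocarbenium ion that Et3SiH reduces from the convex face, anti to C4 (ionic hydrogenation; sets 3S with the chain on the concave face), and CF3CO2H then cleaves the Boc group.

Step 11
Reactants: 20 12-bromododecan-1-ol
Product: 21 (12-bromododecyloxy)(tert-butyl)dimethylsilane
Conditions: t-BuMe2SiCl, imidazole, DMF, rt
Reagents that add atoms: tert-butyldimethylsilyl chloride, CC(C)(C)[Si](C)(C)Cl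
Why: Silyl protection keeps the alcohol from quenching the picolyl anion in the next step.

Step 12
Reactants: 22 3-methylpyridine (1.2 equiv); 21 (12-bromododecyloxy)(tert-butyl)dimethylsilane
Product: 24 3-[13-[(tert-butyldimethylsilyl)oxy]tridecyl]pyridine, via 3-picolyllithium 23 (not isolated)
Conditions: LiN(i-Pr)2 (1.2 equiv), THF, −78 °C; then 21, −78 °C to rt
Reagents that add atoms: none
Why: Lateral lithiation of 3-picoline and SN2 alkylation by the primary bromide give the 13-carbon chain.

Step 13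
Reactants: 24 silyl ether from step 12
Product: 25 13-(pyridin-3-yl)tridecan-1-ol
Conditions: Bu4NF, THF, rt
Reagents that add atoms: none
Why: Fluoride cleaves the Si–O bond (desilylation).

Step 14
Reactants: 25 13-(pyridin-3-yl)tridecan-1-ol
Product: 26 13-(pyridin-3-yl)tridecanal
Conditions: Dess–Martin periodinane, CH2Cl2, rt
Reagents that add atoms: none
Why: Dess–Martin oxidation stops at the aldehyde and tolerates the pyridine.

Step 15
Reactants: 19 (3S,3aS,6aR)-3-[8-(pyridin-3-yl)octyl]hexahydro-1H-cyclopenta[c]isoxazole; 26 13-(pyridin-3-yl)tridecanal (1.2 equiv)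
Product: 28 pyrinodemin B, via isoxazolidinium ion 27 (not isolated)
Conditions: NaBH(OAc)3 (1.5 equiv), AcOH (1 equiv), ClCH2CH2Cl, rt
Reagents that add atoms: none
Why: Reductive amination: the N–H isoxazolidine condenses with the aldehyde to an N-alkylidene isoxazolidinium ion that the borohydride reduces without touching the N–O bond or any stereocentre.

**Compound list**
1 | 2,5-dimethoxytetrahydrofuran | COC1CCC(OC)O1 | starting material
2 | succinaldehyde | O=CCCC=O | intermediate
3 | (triphenylphosphoranylidene)acetaldehyde | O=CC=P(c1ccccc1)(c1ccccc1)c1ccccc1 | starting material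
4 | (E)-hex-2-enedial | O=C/C=C/CCC=O | intermediate
5 | tert-butyl N-hydroxycarbamate | CC(C)(C)OC(=O)NO | starting material
6 | tert-butyl N-[(tert-butyldimethylsilyl)oxy]carbamate | CC(C)(C)OC(=O)NO[Si](C)(C)C(C)(C)C | intermediate
7 | tert-butyl N-[(tert-butyldimethylsilyl)oxy]-N-[(1R)-2-formyl-3-hydroxycyclopentyl]carbamate (aldol adduct, not isolated) | O=CC1C(O)CC[C@H]1N(O[Si](C)(C)C(C)(C)C)C(=O)OC(C)(C)C | intermediate
8 | tert-butyl N-[(tert-butyldimethylsilyl)oxy]-N-[(1R)-2-formylcyclopent-2-en-1-yl]carbamate | O=CC1=CCC[C@H]1N(O[Si](C)(C)C(C)(C)C)C(=O)OC(C)(C)C | intermediate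
9 | 3-bromopyridine | Brc1cccnc1 | starting material
10 | octa-1,7-diyne | C#CCCCCC#C | starting material
11 | 3-(octa-1,7-diyn-1-yl)pyridine | C#CCCCCC#Cc1cccnc1 | intermediate
12 | lithium 8-(pyridin-3-yl)octa-1,7-diyn-1-ide (not isolated) | [Li]C#CCCCCC#Cc1cccnc1 | intermediate
13 | tert-butyl N-[(tert-butyldimethylsilyl)oxy]-N-[(1R)-2-[1-hydroxy-9-(pyridin-3-yl)nona-2,8-diyn-1-yl]cyclopent-2-en-1-yl]carbamate | OC(C#CCCCCC#Cc1cccnc1)C1=CCC[C@H]1N(O[Si](C)(C)C(C)(C)C)C(=O)OC(C)(C)C | intermediate
14 | tert-butyl N-[(tert-butyldimethylsilyl)oxy]-N-[(1R)-2-[9-(pyridin-3-yl)nona-2,8-diynoyl]cyclopent-2-en-1-yl]carbamate | O=C(C#CCCCCC#Cc1cccnc1)C1=CCC[C@H]1N(O[Si](C)(C)C(C)(C)C)C(=O)OC(C)(C)C | intermediate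
15 | tert-butyl N-[(tert-butyldimethylsilyl)oxy]-N-[(1R,2S)-2-[9-(pyridin-3-yl)nonanoyl]cyclopentyl]carbamate | O=C(CCCCCCCCc1cccnc1)[C@H]1CCC[C@H]1N(O[Si](C)(C)C(C)(C)C)C(=O)OC(C)(C)C | intermediate
16 | tert-butyl N-hydroxy-N-[(1R,2S)-2-[9-(pyridin-3-yl)nonanoyl]cyclopentyl]carbamate (not isolated) | O=C(CCCCCCCCc1cccnc1)[C@H]1CCC[C@H]1N(O)C(=O)OC(C)(C)C | intermediate
17 | tert-butyl (3aS,6aR)-3-hydroxy-3-[8-(pyridin-3-yl)octyl]hexahydro-1H-cyclopenta[c]isoxazole-1-carboxylate | CC(C)(C)OC(=O)N1OC(O)(CCCCCCCCc2cccnc2)[C@H]2CCC[C@H]21 | intermediate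
18 | tert-butyl (3S,3aS,6aR)-3-[8-(pyridin-3-yl)octyl]hexahydro-1H-cyclopenta[c]isoxazole-1-carboxylate (not isolated) | CC(C)(C)OC(=O)N1O[C@@H](CCCCCCCCc2cccnc2)[C@H]2CCC[C@H]21 | intermediate
19 | (3S,3aS,6aR)-3-[8-(pyridin-3-yl)octyl]hexahydro-1H-cyclopenta[c]isoxazole | N1O[C@@H](CCCCCCCCc2cccnc2)[C@H]2CCC[C@H]21 | intermediate
20 | 12-bromododecan-1-ol | OCCCCCCCCCCCCBr | starting material
21 | (12-bromododecyloxy)(tert-butyl)dimethylsilane | CC(C)(C)[Si](C)(C)OCCCCCCCCCCCCBr | intermediate
22 | 3-methylpyridine | Cc1cccnc1 | starting material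
23 | 3-picolyllithium (not isolated) | [Li]Cc1cccnc1 | intermediate
24 | 3-[13-[(tert-butyldimethylsilyl)oxy]tridecyl]pyridine | CC(C)(C)[Si](C)(C)OCCCCCCCCCCCCCc1cccnc1 | intermediate
25 | 13-(pyridin-3-yl)tridecan-1-ol | OCCCCCCCCCCCCCc1cccnc1 | intermediate
26 | 13-(pyridin-3-yl)tridecanal | O=CCCCCCCCCCCCCc1cccnc1 | intermediate
27 | (3S,3aS,6aR)-3-[8-(pyridin-3-yl)octyl]-1-[13-(pyridin-3-yl)tridecylidene]hexahydro-1H-cyclopenta[c]isoxazol-1-ium (not isolated) | c1cncc(CCCCCCCCCCCCC=[N+]2O[C@@H](CCCCCCCCc3cccnc3)[C@H]3CCC[C@H]32)c1 | intermediate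
28 | pyrinodemin B, 3-[13-[(3S,3aS,6aR)-3-[8-(pyridin-3-yl)octyl]hexahydro-1H-cyclopenta[c]isoxazol-1-yl]tridecyl]pyridine | c1cncc(CCCCCCCCCCCCCN2O[C@@H](CCCCCCCCc3cccnc3)[C@H]3CCC[C@H]32)c1 | target

**Totals**
Total step count: 15.
Longest linear sequence: 9 steps (1, 2, 4, 6, 7, 8, 9, 10, 15).

**Steps most likely to fail**

Step 4. The cascade has no direct precedent on this substrate. The enamine may be hydrolysed before it closes the ring, the carbamate may be lost by E1cB after the aldol step (a Morita–Baylis–Hillman-type outcome), or the ee may erode through reversible addition. Fallback (ring first, nitrogen second): it sets out from 4. An intramolecular Morita–Baylis–Hillman reaction (PBu3, or imidazole with L-proline) gives racemic 5-hydroxycyclopent-1-ene-1-carbaldehyde F1. Boc2O with DMAP converts this into racemic tert-butyl (2-formylcyclopent-2-en-1-yl) carbonate F2. A cinchona-dimer Lewis base such as (DHQD)2PHAL or (DHQ)2PHAL then mediates SN2′/SN2′ allylic substitution of F2 by 6 in a dynamic kinetic asymmetric transformation; the quinidine- or quinine-derived dimer is chosen to deliver the (R) product. The fallback comes back to the route at 8.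

Step 8. The pyridine may slow the palladium, the allylic C–N bond or the N–O bond may be hydrogenolysed, or cis selectivity may be incomplete. Fallback (sp3 chain plus hydride conjugate reduction, no H2): it sets out from 8. Addition of oct-7-enylmagnesium bromide gives tert-butyl N-[(tert-butyldimethylsilyl)oxy]-N-[(1R)-2-(1-hydroxynon-8-en-1-yl)cyclopent-2-en-1-yl]carbamate F3. Hydroboration of the terminal alkene with 9-BBN and B-alkyl Suzuki–Miyaura coupling with 9 (Pd(dppf)Cl2, K3PO4) gives the 1-hydroxy-9-(pyridin-3-yl)nonyl analogue F4. Dess–Martin oxidation gives the enone tert-butyl N-[(tert-butyldimethylsilyl)oxy]-N-[(1R)-2-[9-(pyridin-3-yl)nonanoyl]cyclopent-2-en-1-yl]carbamate F5. Conjugate reduction with [(Ph3P)CuH]6 and protonation of the enolate comes back to the route at 15; any trans epimer can still equilibrate through the enol before ring closure.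

Step 10. The N-acylated oxocarbenium ion may form sluggishly, or the Boc group may be lost first to leave a protonated hydroxylamine that does not close; facial selectivity at C3 could also be lower than expected. Fallback (SN2 ring closure instead of oxocarbenium reduction): it sets out from 15. Reagent-controlled reduction with (S)-Me-CBS oxazaborolidine and catecholborane gives tert-butyl N-[(tert-butyldimethylsilyl)oxy]-N-[(1R,2S)-2-[(1R)-1-hydroxy-9-(pyridin-3-yl)nonyl]cyclopentyl]carbamate F6. HF·pyridine gives the N-hydroxy carbamate tert-butyl N-hydroxy-N-[(1R,2S)-2-[(1R)-1-hydroxy-9-(pyridin-3-yl)nonyl]cyclopentyl]carbamate F7. An intramolecular Mitsunobu reaction (PPh3, DIAD) closes the O–C3 bond with inversion and comes back to the route at 18, which CF3CO2H converts into 19.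

**Further compounds**
F1 | step 4 | rac-5-hydroxycyclopent-1-ene-1-carbaldehyde | O=CC1=CCCC1O
F2 | step 4 | rac-tert-butyl (2-formylcyclopent-2-en-1-yl) carbonate | O=CC1=CCCC1OC(=O)OC(C)(C)C
F3 | step 8 | tert-butyl N-[(tert-butyldimethylsilyl)oxy]-N-[(1R)-2-(1-hydroxynon-8-en-1-yl)cyclopent-2-en-1-yl]carbamate | OC(CCCCCCC=C)C1=CCC[C@H]1N(O[Si](C)(C)C(C)(C)C)C(=O)OC(C)(C)C
F4 | step 8 | tert-butyl N-[(tert-butyldimethylsilyl)oxy]-N-[(1R)-2-[1-hydroxy-9-(pyridin-3-yl)nonyl]cyclopent-2-en-1-yl]carbamate | OC(CCCCCCCCc1cccnc1)C1=CCC[C@H]1N(O[Si](C)(C)C(C)(C)C)C(=O)OC(C)(C)C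
F5 | step 8 | tert-butyl N-[(tert-butyldimethylsilyl)oxy]-N-[(1R)-2-[9-(pyridin-3-yl)nonanoyl]cyclopent-2-en-1-yl]carbamate | O=C(CCCCCCCCc1cccnc1)C1=CCC[C@H]1N(O[Si](C)(C)C(C)(C)C)C(=O)OC(C)(C)C
F6 | step 10 | tert-butyl N-[(tert-butyldimethylsilyl)oxy]-N-[(1R,2S)-2-[(1R)-1-hydroxy-9-(pyridin-3-yl)nonyl]cyclopentyl]carbamate | O[C@H](CCCCCCCCc1cccnc1)[C@H]1CCC[C@H]1N(O[Si](C)(C)C(C)(C)C)C(=O)OC(C)(C)C
F7 | step 10 | tert-butyl N-hydroxy-N-[(1R,2S)-2-[(1R)-1-hydroxy-9-(pyridin-3-yl)nonyl]cyclopentyl]carbamate | O[C@H](CCCCCCCCc1cccnc1)[C@H]1CCC[C@H]1N(O)C(=O)OC(C)(C)C
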